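Yanuthone L is compound 17. The ring is numbered C1 (ketone), C2 (quaternary oxirane carbon bearing the chain), C3 (oxirane CH), C4 (CH–OAc), C5 (C–CH3), C6 (=CH). In the tricyclic compounds the six-membered ring keeps these numbers. Its concave face carries the bonds from C5 and C6 to the norbornene bridgeheads and lies under the norbornene CH=CH bridge; its convex face carries C5–CH3 and C6–H.

## Analysis of the target

Compound 17 is a cyclohex-2-enone in which all six ring carbons are functionalised: a C1 ketone, a C2–C3 oxirane, a C4 acetoxy group and a C5=C6 alkene bearing the C5 methyl. The three stereocentres C2, C3 and C4 are contiguous. C2 and C3 are tied cis by the oxirane, the C4 acetoxy oxygen sits on the same face as the oxirane oxygen, and the absolute configuration is 2R,3R,4R in this numbering. The chain on C2 is a (2E,6E,10E)-12-hydroxyfarnesyl unit with three trisubstituted alkenes and a primary allylic alcohol. Sensitive groups are the α,β-epoxy ketone (base, nucleophiles, Lewis acids) and the γ-acetoxy enone (γ-deprotonation with loss of acetate or ring opening leads to aromatic material). The polyene chain is attacked by every electrophilic oxidant and cyclises under acid. The difficulties are the quaternary oxirane carbon, the cis relation between the oxirane and the C4 oxygen, and the need to bring in the oxirane oxygen without touching the chain alkenes. The strategy rests on two features: the C5=C6 alkene can be stored as a cyclopentadiene adduct whose folded tricycle distinguishes the two faces of the six-membered ring, and C2 lies between carbonyl groups at C1 and C3 once C3 is raised to the ketone level. The chain and a chlorine can then be put on C2 by enol chemistry, and the oxirane is closed reductively, so that the chain never meets an epoxidising agent.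

## Retrosynthetic reasoning

**17 to 16.** The O–Si bond of the chain is cut last. A silyl ether on the primary allylic oxygen is the only protecting group of the route, and its removal under buffered fluoride conditions avoids base, which the γ-acetoxy epoxy enone would not tolerate.

**16 to 15 and 3.** The C5–C and C6–C bonds to cyclopentadiene 3 are re-formed in the retrosynthetic sense. The enone alkene is hidden until the end, so that C5 and C6 are sp3 during all stereochemical work. Cycloreversion is forced thermally and needs no reagent.

**15 to 14.** The acetyl C–O bond is cut. Acetylation comes after the oxirane because the free C4 hydroxyl is needed as a ligand in the key step.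

**14 to 12 through 13.** The C2–O bond of the oxirane and the C3–H bond are cut, leading back to the 2-chloro-1,3-dione 12. This is the central disconnection. It turns an epoxidation, impossible beside three chain alkenes, into a hydride reduction followed by an intramolecular displacement. The forward reaction has to reduce C3 and not C1, deliver hydride to the convex face so that the C3 oxygen in chlorohydrin 13 is concave and anti to the convex C–Cl bond, and close the ring before anything else happens.

**12 to 11.** The C2–Cl bond is cut. Chlorine is introduced last at C2 because the electrophile enters from the convex face and pushes the substituent already present to the concave face. The order chain first, chlorine second therefore gives the C2 configuration the closure needs.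

**11 to 6 and 10.** The C2–C1' bond is cut between the dione carbon and the allylic terminus of the chain. A stabilised dione enolate and a π-allyl palladium complex join them under near-neutral conditions, C-selectively, without a strong base beside the α-ketol.

**10 to 9, 8 and 7.** The chain is traced to (2E,6E)-farnesol 7. The terminal oxygen comes from a selenium dioxide allylic oxidation of the acetate 8, which selects the E-methyl group of the terminal alkene. The acetate then serves as the leaving group for the coupling.

**6 to 5 to 4.** The C3 carbonyl of 6 is the hydrolysed enol ether of 5, and the C4–H bond of 5 comes from reduction of 4. In 4 the C1 carbonyl is a vinylogous ester and only C4 is a reactive ketone. The methoxy group thus differentiates the two quinone carbonyls and later delivers the C3 ketone.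

**4 to 2 and 3; 2 to 1.** The two ring-fusion bonds are cut to give quinone 2 and cyclopentadiene 3. The methyl-bearing alkene of 2 is the dienophile because the other alkene is deactivated by its methoxy group. This cycloaddition is the only source of absolute configuration. Quinone 2 comes from phenol 1 by para oxidation.

## Alternatives that were turned down

**Alternative 1:** The two ring C–O bonds at C1 and C4 are disconnected to a conjugated diene, 5-methyl-2-(silyloxyfarnesyl)cyclohexa-1,3-diene A1. Its single methyl stereocentre at C5 would be taken from a terpene of the chiral pool and erased at the end when C5=C6 is introduced.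
- Forward key step: Pd(OAc)2 (divalent palladium) with a quinone reoxidant, lithium acetate and catalytic lithium chloride in acetic acid adds two acetates cis across the diene to give the cis-1,4-diacetate A2, with the alkene moved to C2=C3.
- For it: one catalytic step makes both C–O bonds with a defined cis relation, no asymmetric catalyst is needed, and there is no high-temperature step. On these points it is stronger than the chosen route.
- Against it: the only control of the absolute sense is a lone methyl group two atoms from the nearest reacting carbon, and any shortfall in facial selectivity becomes a shortfall in enantiomeric purity once C5 is made planar. The electrophilic palladium and the π-allyl intermediate sit beside a homoallylic chain alkene that can insert. Afterwards the two acetates of A2 must be told apart, the C2=C3 alkene must be epoxidised syn by hydroxyl direction in the presence of the chain, and C5=C6 must be dehydrogenated.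
- Comparison: the chosen route fixes all three ring stereocentres from the rigid shape of one tricycle and needs no differentiation of like groups.

**Alternative 2:** All four ring C–O bonds at C2 to C5 are disconnected to dioxygen and the diene A3, the triethylsilyl ether of 5-methyl-2-(silyloxyfarnesyl)cyclohexa-2,4-dien-1-ol.
- Forward key step: sensitised singlet oxygen adds across C2 and C5 anti to the C1 silyloxy group, and cobalt tetraphenylporphyrin (divalent cobalt) rearranges the endoperoxide in the same flask to the syn-bisepoxide A4.
- For it: it has clearly the best step economy for oxygen introduction. Oxidation of C1 and base-induced opening of the C4–C5 oxirane would give the enone and the cis C4 hydroxyl in two further operations, with no temporary ring.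
- Against it: each of the three trisubstituted chain alkenes is a good substrate for the ene reaction of singlet oxygen, with reactivity of the same order as a cyclohexadiene, so chemoselectivity is structurally unfavourable. Facial control rests on one allylic silyloxy group, and enantiopure A3 needs its own synthesis.
- Comparison: the chosen route is longer, but the chain is exposed only to a π-allyl alkylation, an enol chlorination and a borohydride.

**Alternative 3:** The C1–C2 bond is disconnected to the acyclic Z-keto-enal A5, whose C3/C4 trans-diol acetonide comes from tartrate.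
- Forward key step: a chiral triazolium-derived carbene converts the aldehyde carbon into an acyl anion equivalent that adds to the C2 ketone, closing the ring and creating the tertiary carbinol in A6.
- For it: C3 and C4 come with secure absolute configuration from the chiral pool, the ring and the quaternary centre form in one step, and no oxidant meets the chain. On the origin of absolute configuration it is stronger than the chosen route.
- Against it: an enal with a carbene tends to react as a homoenolate, which here would give a lactone with the ketone. The ketone of A5 is β,γ-unsaturated and will slip into conjugation under the basic conditions. The Z-enal can isomerise. After the closure the C2–C3 oxirane still has to be made by activating the C3 hydroxyl selectively beside the allylic C4 hydroxyl and displacing it with inversion.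
- Comparison: the chosen route forms the oxirane in the same operation that sets C3.

Key step: step 10

Remarks on the chemistry: cyclopentadiene 3 is used freshly distilled from its commercial dimer. The sense of induction in step 2 is assigned from the accepted binding model of the catalyst; the antipodal catalyst would be used if the assignment proved opposite.

## Route

Step 1
Reactants: 1 3-methoxy-5-methylphenol
Product: 2 2-methoxy-6-methyl-1,4-benzoquinone
Conditions: (KSO3)2NO (2.2 equiv), KH2PO4, H2O/acetone, 0 °C to rt
Reagents that add atoms: potassium nitrosodisulfonate (Fremy's salt), [K+].[K+].[O]N(S(=O)(=O)[O-])S(=O)(=O)[O-]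
Why: Teuber oxidation; the nitroxyl radical removes the phenolic hydrogen, a second equivalent couples at the free para carbon between the methoxy and methyl groups, and loss of imidodisulfonate gives the para-quinone.

Step 2
Reactants: 2 2-methoxy-6-methyl-1,4-benzoquinone; 3 cyclopentadiene
Product: 4 (4aS,5R,8S,8aR)-2-methoxy-8a-methyl-4a,5,8,8a-tetrahydro-5,8-methanonaphthalene-1,4-dione (endo adduct across C5=C6)
Conditions: 3 (3 equiv), (S)-3,3-diphenyl-1-(2-methylphenyl)tetrahydro-1H,3H-pyrrolo[1,2-c][1,3,2]oxazaborole (20 mol %), HNTf2 (18 mol %), CH2Cl2, −78 °C
Reagents that add atoms: none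
Why: Catalytic enantioselective Diels–Alder reaction of a quinone with a protonated chiral oxazaborolidine; the acid binds the more basic C1 carbonyl (vinylogous ester carbonyl) with a C6–H···O contact and so activates the methyl-bearing C5=C6 bond, the C2=C3 bond being deactivated by its methoxy group; the diene adds endo to the face away from the shielding phenyl group, which sets C5, C6 and both bridgeheads at once.

Step 3
Reactants: 4 endo adduct
Product: 5 tricyclic hydroxy enone: C4 carbonyl of 4 reduced to C4–OH on the concave face (anti to C5–CH3); C1 ketone and C2=C3 methyl enol ether kept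
Conditions: NaBH4, CeCl3·7H2O, MeOH, −78 °C
Reagents that add atoms: none
Why: Luche reduction; C4 is the only carbonyl not deactivated as a vinylogous ester, cerium suppresses conjugate reduction, and hydride enters from the open convex face, so the hydroxyl lies on the concave face (sets C4).

Step 4
Reactants: 5 tricyclic hydroxy enone
Product: 6 tricyclic 4-hydroxy-5-methylcyclohexane-1,3-dione (C4–OH concave; enolised between C1 and C3)
Conditions: 1 M HCl, THF, rt
Reagents that add atoms: water, O
Why: Acid hydrolysis of a vinylogous ester; water adds to the protonated enol ether at C3 and methanol leaves; the C4 hydroxyl is α, not β, to the new carbonyl and cannot eliminate, and the dione rests as its enol, which keeps C4–H from exchanging.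

Step 5
Reactants: 7 (2E,6E)-farnesol
Product: 8 (2E,6E)-farnesyl acetate
Conditions: Ac2O, pyridine, DMAP (cat.), CH2Cl2, 0 °C to rt
Reagents that add atoms: acetic anhydride, CC(=O)OC(C)=O
Why: Nucleophilic catalysis of acyl transfer to a primary allylic alcohol; the acetate protects C1 during the oxidation and later serves as the leaving group.

Step 6
Reactants: 8 (2E,6E)-farnesyl acetate
Product: 9 (2E,6E,10E)-12-hydroxy-3,7,11-trimethyldodeca-2,6,10-trien-1-yl acetate
Conditions: SeO2 (0.1 equiv), t-BuOOH (70% aq., 3 equiv), salicylic acid (0.1 equiv), CH2Cl2, rt
Reagents that add atoms: tert-butyl hydroperoxide, CC(C)(C)OO (oxygen passed on through SeO2, O=[Se]=O)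
Why: Selenium dioxide allylic oxidation (ene reaction, then 2,3-sigmatropic shift); the electron-rich terminal alkene reacts first and the E-methyl group is oxidised, which gives the 10E allylic alcohol; the alkene next to the acetate is deactivated.

Step 7
Reactants: 9 12-hydroxyfarnesyl acetate
Product: 10 (2E,6E,10E)-12-(tert-butyldiphenylsilyloxy)-3,7,11-trimethyldodeca-2,6,10-trien-1-yl acetate
Conditions: TBDPSCl, imidazole, DMF, rt
Reagents that add atoms: tert-butyldiphenylsilyl chloride, CC(C)(C)[Si](Cl)(c1ccccc1)c1ccccc1
Why: Imidazole-promoted silylation of a primary alcohol; the silyl ether survives base, borohydride, acylation and heat, and is removed at the end by fluoride.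

Step 8
Reactants: 6 tricyclic hydroxy dione; 10 silyloxyfarnesyl acetate
Product: 11 tricyclic 2-(silyloxyfarnesyl)-4-hydroxy-5-methylcyclohexane-1,3-dione (drawn as the C3 enol; chain 2E,6E,10E)
Conditions: Pd(PPh3)4 (5 mol %, zerovalent palladium), DBU (1.1 equiv), THF, 0 °C to rt
Reagents that add atoms: none
Why: Tsuji–Trost allylation; oxidative addition to the allylic acetate gives the η3-farnesyl complex, and the soft dione enolate attacks its unsubstituted terminus to give the linear C2-alkylated product; O-allylated material re-ionises under the conditions, and the C4 hydroxyl is not nucleophilic enough to compete.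

Step 9
Reactants: 11 tricyclic 2-farnesyl dione
Product: 12 tricyclic 2-chloro-2-(silyloxyfarnesyl)-4-hydroxy-5-methylcyclohexane-1,3-dione (Cl convex; chain concave; C4–OH concave)
Conditions: N-chlorosuccinimide (1.0 equiv), CH2Cl2, 0 °C
Reagents that add atoms: N-chlorosuccinimide, O=C1CCC(=O)N1Cl
Why: Electrophilic chlorination of the dione enol, which is far more nucleophilic than the chain alkenes; chlorine enters from the convex face because the concave face of C2 lies under the norbornene alkene, and this sets C2 with chlorine convex.

Step 10
Reactants: 12 tricyclic 2-chloro dione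
Product: 14 tricyclic epoxy ketone alcohol (C2–C3 oxirane and C4–OH both concave; chain convex at C2; C1 ketone), via trans-chlorohydrin 13 (not isolated)
Conditions: Zn(BH4)2 (0.5 equiv), Et2O, −40 to −10 °C; then MeOH, K2CO3, 0 °C
Reagents that add atoms: none
Why: Reduction of an α-chloro ketone and closure of the trans-chlorohydrin, the ring-closing half of a Darzens reaction reached by hydride addition; the closest known reaction type is the reduction of 2-chloro-1,3-dicarbonyl compounds to chlorohydrins and their base-induced conversion into glycidic carbonyl compounds. Zinc binds the C4 hydroxyl and the C3 carbonyl oxygen in a five-membered chelate, which activates C3 over the unchelated C1 ketone. Hydride reaches C3 from the convex face because the concave face is covered by the norbornene CH=CH bridge, so C3–H is convex and the C3 oxygen concave (the fold of the tricycle sets C3). In 13 this oxygen is anti to the convex C2–Cl bond, and once methanol has destroyed the remaining hydride, carbonate generates the alkoxide, which displaces chloride from the rear at the tertiary α-keto carbon with inversion (the C2 configuration from step 9 sets C2, oxygen concave and chain convex). The oxirane closes in the 3-exo-tet mode. The step needs C3 over C1 selectivity (chelation to the free C4 hydroxyl), convex hydride delivery in spite of the neighbouring chlorine (shape of the endo tricycle) and no second reduction at C1 (substoichiometric hydride, low temperature). The C4 oxygen and the oxirane oxygen end up cis, as 17 requires.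

Step 11
Reactants: 14 tricyclic epoxy ketone alcohol
Product: 15 tricyclic epoxy ketone acetate (C4–OAc and oxirane both concave)
Conditions: Ac2O, pyridine, DMAP (cat.), CH2Cl2, 0 °C to rt
Reagents that add atoms: acetic anhydride, CC(=O)OC(C)=O
Why: DMAP-catalysed acetylation of the only free hydroxyl; the cis epoxy alcohol cannot undergo epoxide migration because the hydroxyl is on the same face as the oxirane oxygen.

Step 12
Reactants: 15 tricyclic epoxy ketone acetate
Product: 16 (1R,5R,6R)-1-[(2E,6E,10E)-12-(tert-butyldiphenylsilyloxy)-3,7,11-trimethyldodeca-2,6,10-trien-1-yl]-4-methyl-2-oxo-7-oxabicyclo[4.1.0]hept-3-en-5-yl acetate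
Conditions: Ph2O, 230 °C, 15–30 min, argon stream
Reagents that add atoms: none
Why: Retro-Diels–Alder reaction; the cycloreversion releases cyclopentadiene, helped by the quaternary C5 and by conjugation of the new C5=C6 bond with the C1 ketone, and the volatile diene is swept out so that it cannot add back; C2, C3 and C4 are not touched.

Step 13
Reactants: 16 silyl ether of yanuthone L
Product: 17 yanuthone L, (1R,5R,6R)-1-[(2E,6E,10E)-12-hydroxy-3,7,11-trimethyldodeca-2,6,10-trien-1-yl]-4-methyl-2-oxo-7-oxabicyclo[4.1.0]hept-3-en-5-yl acetate
Conditions: HF·pyridine, pyridine, THF, 0 °C to rt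
Reagents that add atoms: none
Why: Fluoride-driven cleavage of a primary silyl ether under buffered, weakly acidic conditions that leave the oxirane, the acetate and the base-sensitive γ-acetoxy enone alone.

## Compound list

1 | 3-methoxy-5-methylphenol | COc1cc(C)cc(O)c1 | starting material
2 | 2-methoxy-6-methyl-1,4-benzoquinone | COC1=CC(=O)C=C(C)C1=O | intermediate
3 | cyclopentadiene | C1C=CC=C1 | starting material
4 | (4aS,5R,8S,8aR)-2-methoxy-8a-methyl-4a,5,8,8a-tetrahydro-5,8-methanonaphthalene-1,4-dione, endo adduct | O=C1C(OC)=CC(=O)[C@H]2[C@H]3C=C[C@H](C3)[C@@]12C | intermediate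
5 | tricyclic hydroxy enone, C4–OH concave, core as in 4 | O[C@H]1C(OC)=CC(=O)[C@H]2[C@H]3C=C[C@H](C3)[C@@]12C | intermediate
6 | tricyclic 4-hydroxy-5-methylcyclohexane-1,3-dione, C4–OH concave, core as in 4 | O[C@H]1C(=O)CC(=O)[C@H]2[C@H]3C=C[C@H](C3)[C@@]12C | intermediate
7 | (2E,6E)-farnesol | CC(C)=CCC/C(C)=C/CC/C(C)=C/CO | starting material
8 | (2E,6E)-farnesyl acetate | CC(C)=CCC/C(C)=C/CC/C(C)=C/COC(C)=O | intermediate
9 | (2E,6E,10E)-12-hydroxy-3,7,11-trimethyldodeca-2,6,10-trien-1-yl acetate | OC/C(C)=C/CC/C(C)=C/CC/C(C)=C/COC(C)=O | intermediate
10 | (2E,6E,10E)-12-(tert-butyldiphenylsilyloxy)-3,7,11-trimethyldodeca-2,6,10-trien-1-yl acetate | CC(C)(C)[Si](c1ccccc1)(c1ccccc1)OC/C(C)=C/CC/C(C)=C/CC/C(C)=C/COC(C)=O | intermediate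
11 | tricyclic 2-(silyloxyfarnesyl)-4-hydroxy-5-methylcyclohexane-1,3-dione, C3 enol tautomer shown, core as in 4 | O[C@H]1C(O)=C(C/C=C(\C)CC/C=C(\C)CC/C=C(\C)CO[Si](c4ccccc4)(c4ccccc4)C(C)(C)C)C(=O)[C@H]2[C@H]3C=C[C@H](C3)[C@@]12C | intermediate
12 | tricyclic 2-chloro-2-(silyloxyfarnesyl)-4-hydroxy-5-methylcyclohexane-1,3-dione, Cl convex, chain and C4–OH concave | O[C@H]1C(=O)[C@@](Cl)(C/C=C(\C)CC/C=C(\C)CC/C=C(\C)CO[Si](c4ccccc4)(c4ccccc4)C(C)(C)C)C(=O)[C@H]2[C@H]3C=C[C@H](C3)[C@@]12C | intermediate
13 | trans-chlorohydrin: 12 with C3 reduced, C3–OH concave and anti to the convex C2–Cl (not isolated) | O[C@H]1[C@@H](O)[C@@](Cl)(C/C=C(\C)CC/C=C(\C)CC/C=C(\C)CO[Si](c4ccccc4)(c4ccccc4)C(C)(C)C)C(=O)[C@H]2[C@H]3C=C[C@H](C3)[C@@]12C | intermediate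
14 | tricyclic epoxy ketone alcohol, C2–C3 oxirane and C4–OH concave, chain convex | O[C@H]1[C@H]5O[C@@]5(C/C=C(\C)CC/C=C(\C)CC/C=C(\C)CO[Si](c4ccccc4)(c4ccccc4)C(C)(C)C)C(=O)[C@H]2[C@H]3C=C[C@H](C3)[C@@]12C | intermediate
15 | tricyclic epoxy ketone acetate, C4–OAc and oxirane concave | CC(=O)O[C@H]1[C@H]5O[C@@]5(C/C=C(\C)CC/C=C(\C)CC/C=C(\C)CO[Si](c4ccccc4)(c4ccccc4)C(C)(C)C)C(=O)[C@H]2[C@H]3C=C[C@H](C3)[C@@]12C | intermediate
16 | (1R,5R,6R)-1-[(2E,6E,10E)-12-(tert-butyldiphenylsilyloxy)-3,7,11-trimethyldodeca-2,6,10-trien-1-yl]-4-methyl-2-oxo-7-oxabicyclo[4.1.0]hept-3-en-5-yl acetate | CC(=O)O[C@@H]1C(C)=CC(=O)[C@]2(C/C=C(\C)CC/C=C(\C)CC/C=C(\C)CO[Si](c3ccccc3)(c3ccccc3)C(C)(C)C)O[C@H]12 | intermediate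
17 | yanuthone L | CC(=O)O[C@@H]1C(C)=CC(=O)[C@]2(C/C=C(\C)CC/C=C(\C)CC/C=C(\C)CO)O[C@H]12 | target

## Step count and least certain steps

Total step count: 13. Longest linear sequence: 10 steps (steps 1 to 4 and 8 to 13, from 1 to 17).

**Step 10 (key step).** The most likely failure is poor selectivity of hydride delivery. The hydride must enter C3 on the face that also carries the C2 chlorine, against the usual preference of α-chloro ketones for attack anti to the C–Cl bond, and the C1 ketone competes; its reduction would lead to closure onto the other side of C2. Lesser dangers are retro-aldol cleavage of the β-alkoxy ketone before closure and hydroboration of the strained alkene by liberated borane. The step also depends on the C2 configuration from step 9.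

The fallback reverses the order of the C–H and C–Cl bond formations and leaves the route at 11, so it replaces step 9 as well:
- Me3SiCHN2 in MeOH/toluene converts 11 into the C1 methyl enol ether with the C3 ketone kept, F1, which is separated from its regioisomer, the C3 methyl enol ether F2.
- i-Bu2AlH in CH2Cl2 at −78 °C reduces the C3 carbonyl of F1 from the convex face, now with no chlorine and an sp2 C2 beside it, to the allylic alcohol F3 (first stage of a Stork–Danheiser sequence).
- N-chlorosuccinimide in THF/H2O with NaHCO3 chlorinates the enol ether at C2 from the convex face, anti to the C3 carbinol, and water captures the oxocarbenium ion to give chlorohydrin 13 as an isolated compound.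
- K2CO3 in MeOH closes 13 to 14, where the route is rejoined.

**Step 2.** The most likely failure is low enantioselectivity. The catalyst can bind the C1 carbonyl on the side of C2–H instead of C6–H, which does not organise the reacting C5=C6 bond, and the trisubstituted dienophile is slow enough for an unselective background reaction on warming.

The fallback is a resolution, setting out from 2 and 3:
- Uncatalysed cycloaddition in CH2Cl2 at rt gives 4 together with its mirror image, ent-adduct F4.
- NaBH4/CeCl3·7H2O in MeOH reduces the pair to 5 and its mirror image, ent-alcohol F5.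
- A lipase with vinyl acetate acylates one enantiomer of the secondary alcohol. If the faster one is F5, its acetate F6 is removed by chromatography and 5 is carried on. If the faster one is 5, its acetate F7 is separated and cleaved with K2CO3 in MeOH. The route is rejoined at 5.

**Step 8.** The most likely failure is partial loss of the 2E geometry, because the disubstituted terminus of the η3-allyl complex can exchange its syn and anti substituents before attack. O-allylation and a second allylation are lesser problems.

The fallback is a direct displacement, setting out from 10 and 6: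
- K2CO3 in MeOH removes the acetate of 10 to give the allylic alcohol F8.
- CBr4 and PPh3 in CH2Cl2 at 0 °C (Appel reaction) give the allylic bromide F9.
- The potassium enolate of 6 (K2CO3, aqueous THF with Bu4NBr) is alkylated by F9 at C2 by direct SN2 displacement, which cannot change the alkene geometry. The route is rejoined at 11.

**Step 12.** The most likely failure is thermal degradation competing with cycloreversion. The reduced C4 centre lowers the driving force compared with enedione adducts, and at 230 °C the acetate can migrate, the epoxy ketone can isomerise and the 1,5-diene units of the chain can begin to rearrange.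

The fallback moves the cycloreversion one step earlier, so that no ester is present in the hot solution, and sets out from 14:
- Thermolysis of 14 in Ph2O at 230 °C gives the free epoxyquinol silyl ether F10.
- Acetylation of F10 at rt (Ac2O, pyridine, DMAP) gives 16, where the route is rejoined.

## Further compounds

F1 | step 10 | C1 methyl enol ether of 11 with the C3 ketone kept | O[C@H]1C(=O)C(C/C=C(\C)CC/C=C(\C)CC/C=C(\C)CO[Si](c4ccccc4)(c4ccccc4)C(C)(C)C)=C(OC)[C@H]2[C@H]3C=C[C@H](C3)[C@@]12C
F2 | step 10 | C3 methyl enol ether of 11 with the C1 ketone kept (regioisomer of F1) | O[C@H]1C(OC)=C(C/C=C(\C)CC/C=C(\C)CC/C=C(\C)CO[Si](c4ccccc4)(c4ccccc4)C(C)(C)C)C(=O)[C@H]2[C@H]3C=C[C@H](C3)[C@@]12C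
F3 | step 10 | allylic alcohol from F1, C3–OH and C4–OH concave, C1=C2 methyl enol ether | O[C@H]1[C@@H](O)C(C/C=C(\C)CC/C=C(\C)CC/C=C(\C)CO[Si](c4ccccc4)(c4ccccc4)C(C)(C)C)=C(OC)[C@H]2[C@H]3C=C[C@H](C3)[C@@]12C
F4 | step 2 | ent-adduct, (4aR,5S,8R,8aS)-2-methoxy-8a-methyl-4a,5,8,8a-tetrahydro-5,8-methanonaphthalene-1,4-dione | O=C1C(OC)=CC(=O)[C@@H]2[C@@H]3C=C[C@@H](C3)[C@]12C
F5 | step 2 | ent-alcohol, mirror image of 5 | O[C@@H]1C(OC)=CC(=O)[C@@H]2[C@@H]3C=C[C@@H](C3)[C@]12C
F6 | step 2 | acetate of F5 | CC(=O)O[C@@H]1C(OC)=CC(=O)[C@@H]2[C@@H]3C=C[C@@H](C3)[C@]12C
F7 | step 2 | acetate of 5 | CC(=O)O[C@H]1C(OC)=CC(=O)[C@H]2[C@H]3C=C[C@H](C3)[C@@]12C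
F8 | step 8 | (2E,6E,10E)-12-(tert-butyldiphenylsilyloxy)-3,7,11-trimethyldodeca-2,6,10-trien-1-ol | OC/C=C(\C)CC/C=C(\C)CC/C=C(\C)CO[Si](c1ccccc1)(c1ccccc1)C(C)(C)C
F9 | step 8 | (2E,6E,10E)-12-(tert-butyldiphenylsilyloxy)-3,7,11-trimethyldodeca-2,6,10-trien-1-yl bromide | BrC/C=C(\C)CC/C=C(\C)CC/C=C(\C)CO[Si](c1ccccc1)(c1ccccc1)C(C)(C)C
F10 | step 12 | (1R,5R,6R)-5-hydroxy-4-methyl-1-[(2E,6E,10E)-12-(tert-butyldiphenylsilyloxy)-3,7,11-trimethyldodeca-2,6,10-trien-1-yl]-7-oxabicyclo[4.1.0]hept-3-en-2-one | O[C@@H]1C(C)=CC(=O)[C@]2(C/C=C(\C)CC/C=C(\C)CC/C=C(\C)CO[Si](c3ccccc3)(c3ccccc3)C(C)(C)C)O[C@H]12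
A1 | alternative 1 | 5-methyl-2-(silyloxyfarnesyl)cyclohexa-1,3-diene | C[C@@H]1CC=C(C/C=C(\C)CC/C=C(\C)CC/C=C(\C)CO[Si](c2ccccc2)(c2ccccc2)C(C)(C)C)C=C1
A2 | alternative 1 | cis-1,4-diacetoxy-2-(silyloxyfarnesyl)-5-methylcyclohex-2-ene, both acetates syn to the C5 methyl | C[C@@H]1C[C@H](OC(C)=O)C(C/C=C(\C)CC/C=C(\C)CC/C=C(\C)CO[Si](c2ccccc2)(c2ccccc2)C(C)(C)C)=C[C@@H]1OC(C)=O
A3 | alternative 2 | triethylsilyl ether of 5-methyl-2-(silyloxyfarnesyl)cyclohexa-2,4-dien-1-ol | [C@H]1(O[Si](CC)(CC)CC)C(C/C=C(\C)CC/C=C(\C)CC/C=C(\C)CO[Si](c2ccccc2)(c2ccccc2)C(C)(C)C)=CC=C(C)C1
A4 | alternative 2 | syn-bisepoxide with oxiranes at C2–C3 and C4–C5, both anti to the C1 silyloxy group | [C@H]1(O[Si](CC)(CC)CC)[C@]2(C/C=C(\C)CC/C=C(\C)CC/C=C(\C)CO[Si](c4ccccc4)(c4ccccc4)C(C)(C)C)O[C@@H]2[C@@H]3O[C@]3(C)C1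
A5 | alternative 3 | Z-keto-enal with C3/C4 trans acetonide and silyloxyfarnesyl ketone | O=C\C=C(C)/[C@H]1OC(C)(C)O[C@@H]1C(=O)C/C=C(\C)CC/C=C(\C)CC/C=C(\C)CO[Si](c2ccccc2)(c2ccccc2)C(C)(C)C
A6 | alternative 3 | 6-hydroxy-6-(silyloxyfarnesyl)cyclohex-2-enone with C3/C4 trans acetonide | O=C1C=C(C)[C@H]2OC(C)(C)O[C@@H]2[C@]1(O)C/C=C(\C)CC/C=C(\C)CC/C=C(\C)CO[Si](c3ccccc3)(c3ccccc3)C(C)(C)C
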